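**Plan**

- Lignan numbering: Ar1 = 4-hydroxy-3-methoxyphenyl on C7, Ar2 = 3-hydroxy-4,5-dimethoxyphenyl on C7'; ring A = C7–O–C9'–C8'–C8, ring B = C7'–O–C9–C8–C8'.
- Retrosynthetic cuts, in order: C7'–O of ring B (benzylic C–H oxidation), C7–O of ring A (cationic etherification of a triol), C7–C8 (lactone aldol), C7'–C8' (Stobbe condensation, the alkene then being hydrogenated).
- Forward: Ar2 aldehyde and dimethyl succinate give the benzylidene half-ester, then the (R)-β-(Ar2-methyl)butyrolactone; an aldol brings in Ar1; hydride reduction and acid close ring A; DDQ closes ring B; one deprotection ends the route.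
- Feature that allows the late closure: C7' of the ring-A tetrahydrofuran is a benzylic methylene para to the 4-methoxy group of Ar2, so it carries the most hydridic C–H once the Ar1 phenol is acylated, and the C9 hydroxyl on C8 lies cis to it on ring A, placed for a five-membered ether.
- Stereochemistry: C8' from rhodium-catalysed asymmetric hydrogenation; C8 from the anti aldol on the lactone enolate; C7 from trans-selective closure of ring A; C7' from the enforced cis ring fusion with Ar2 exo.

Key step: step 10

Assumption: the (S,S) antipode of Et-DuPHOS is taken to give the R acid in step 2, as the quadrant model for itaconate half-esters predicts; if the rotation of lactone 7 shows the opposite sense, the (R,R) ligand is used in the same way.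

**Route**

Step 1
Reactants: 1 3-hydroxy-4,5-dimethoxybenzaldehyde; 2 dimethyl succinate
Product: 4 (E)-4-(3-hydroxy-4,5-dimethoxyphenyl)-3-(methoxycarbonyl)but-3-enoic acid, via paraconic ester lactone 3 (not isolated)
Conditions: NaOMe (3.5 equiv), 2 (1.5 equiv), MeOH, reflux; then 2 M HCl
Reagents that add atoms: none
Why: Stobbe condensation, in which the succinate enolate adds to the aldehyde, the alkoxide lactonises to 3 and E1cB opening of that lactone gives the carboxylate irreversibly, which places the free acid on the CH2 arm and fixes the E alkene, while the phenoxide, being meta to the formyl group, does not deactivate the aldehyde by resonance (the phenol is left free here because an aryl silyl ether would not survive methoxide).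

Step 2
Reactants: 4 (E)-4-(3-hydroxy-4,5-dimethoxyphenyl)-3-(methoxycarbonyl)but-3-enoic acid
Product: 5 (R)-4-(3-hydroxy-4,5-dimethoxyphenyl)-3-(methoxycarbonyl)butanoic acid
Conditions: H2 (5 bar), [Rh(cod)((S,S)-Et-DuPHOS)]BF4 (1 mol%), NaOMe (10 mol%), MeOH, rt
Reagents that add atoms: none
Why: Rhodium-bisphospholane asymmetric hydrogenation of a Stobbe-type itaconate half-ester, in which the carboxylate arm chelates the metal beside the alkene so that the ligand selects the alkene face and sets C8' as R.

Step 3
Reactants: 5 (R)-4-(3-hydroxy-4,5-dimethoxyphenyl)-3-(methoxycarbonyl)butanoic acid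
Product: 7 (R)-4-(3-hydroxy-4,5-dimethoxybenzyl)dihydrofuran-2(3H)-one, via hydroxy acid 6 (not isolated)
Conditions: KOH (1.0 equiv), EtOH, 0 °C; CaCl2, NaBH4, EtOH, −10 °C → rt; then 3 M HCl, rt
Reagents that add atoms: none
Why: Chemoselective borohydride reduction, in which Ca(BH4)2 formed in the flask reduces the methyl ester but not the potassium carboxylate, and acidification lactonises hydroxy acid 6 to the five-membered lactone with the C8' centre untouched.

Step 4
Reactants: 7 (R)-4-(3-hydroxy-4,5-dimethoxybenzyl)dihydrofuran-2(3H)-one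
Product: 8 (R)-4-{3-[tert-butyl(dimethyl)silyloxy]-4,5-dimethoxybenzyl}dihydrofuran-2(3H)-one
Conditions: TBSCl (1.2 equiv), imidazole (2.5 equiv), DMF, rt
Reagents that add atoms: tert-butyldimethylsilyl chloride, CC(C)(C)[Si](C)(C)Cl
Why: Standard silylation of a phenol, giving an aryl silyl ether that should tolerate amide base, hydride at 0 °C and catalytic acid and that keeps Ar2 as electron-rich as possible for step 10.

Step 5
Reactants: 9 vanillin
Product: 10 4-formyl-2-methoxyphenyl pivalate
Conditions: pivaloyl chloride (1.1 equiv), Et3N, DMAP (cat.), CH2Cl2, 0 °C → rt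
Reagents that add atoms: pivaloyl chloride, CC(C)(C)C(=O)Cl
Why: Acylation of a phenol under nucleophilic catalysis, giving a hindered aryl ester that should not be attacked by the lactone enolate at −78 °C.

Step 6
Reactants: 8 (R)-4-{3-[tert-butyl(dimethyl)silyloxy]-4,5-dimethoxybenzyl}dihydrofuran-2(3H)-one; 10 4-formyl-2-methoxyphenyl pivalate
Product: 12 4-{[(3S,4R)-4-{3-[tert-butyl(dimethyl)silyloxy]-4,5-dimethoxybenzyl}-2-oxotetrahydrofuran-3-yl](hydroxy)methyl}-2-methoxyphenyl pivalate (both C7 carbinol epimers), via lithium enolate 11 (not isolated)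
Conditions: LiN(iPr)2 (1.05 equiv), THF, −78 °C; then 10, −78 °C; AcOH, −78 °C
Reagents that add atoms: none
Why: Aldol addition of a lithium lactone enolate, in which the aldehyde approaches the face opposite the C8' arylmethyl group and so sets C8 (3S) trans to C8', while the C7 carbinol forms as a mixture that does not matter because C7 is ionised in step 8.

Step 7
Reactants: 12 aldol adduct (both C7 carbinol epimers)
Product: 13 (2R,3R)-2-[(4-hydroxy-3-methoxyphenyl)(hydroxy)methyl]-3-{3-[tert-butyl(dimethyl)silyloxy]-4,5-dimethoxybenzyl}butane-1,4-diol (both C7 epimers)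
Conditions: LiAlH4 (4 equiv), THF, 0 °C; then H2O, 15% aq. NaOH, H2O
Reagents that add atoms: none
Why: LiAlH4 reduction opens the lactone to the C9 and C9' primary alcohols and cleaves the aryl pivalate in the same operation, which frees the Ar1 phenol needed for mild ionisation in step 8, while the aryl silyl ether should survive at 0 °C.

Step 8
Reactants: 13 triol (both C7 epimers)
Product: 15 [(2S,3R,4R)-4-{3-[tert-butyl(dimethyl)silyloxy]-4,5-dimethoxybenzyl}-2-(4-hydroxy-3-methoxyphenyl)tetrahydrofuran-3-yl]methanol, via para-hydroxybenzylic cation 14 (not isolated)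
Conditions: camphorsulfonic acid (0.1 equiv), CH2Cl2, 0 °C
Reagents that add atoms: none
Why: Acid-catalysed SN1 cycloetherification, in which only the para-hydroxybenzylic C7 alcohol ionises (cation 14, a protonated quinone methide), the C9' hydroxyl closes ring A by 5-exo-trig attack because the C9 hydroxyl could only form an oxetane, and the aryl group settles trans to the C8 hydroxymethyl group so that both carbinol epimers converge on 7S.

Step 9
Reactants: 15 ring-A tetrahydrofuran with free Ar1 phenol
Product: 16 4-[(2S,3R,4R)-4-{3-[tert-butyl(dimethyl)silyloxy]-4,5-dimethoxybenzyl}-3-(hydroxymethyl)tetrahydrofuran-2-yl]-2-methoxyphenyl pivalate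
Conditions: pivaloyl chloride (1.05 equiv), K2CO3 (1.5 equiv), acetone, 0 °C → rt
Reagents that add atoms: pivaloyl chloride, CC(C)(C)C(=O)Cl
Why: Chemoselective O-acylation, since carbonate deprotonates only the phenol and the phenoxide is acylated much faster than the neutral primary C9 alcohol, which must stay free as the nucleophile of step 10.

Step 10
Reactants: 16 ring-A tetrahydrofuran with Ar1 pivalate, Ar2 silyl ether and free C9 hydroxyl
Product: 18 4-[(1S,3aR,4S,6aR)-4-{3-[tert-butyl(dimethyl)silyloxy]-4,5-dimethoxyphenyl}tetrahydro-1H,3H-furo[3,4-c]furan-1-yl]-2-methoxyphenyl pivalate, via C7' benzylic cation 17 (not isolated)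
Conditions: DDQ (1.1 equiv), 4 Å molecular sieves, CH2Cl2, 0 °C → rt; then aq. NaHCO3
Reagents that add atoms: none
Why: The quinone should pair with the electron-rich Ar2 ring and remove hydride (in one event or by electron then hydrogen-atom transfer) from the C7' methylene, giving cation 17 with its charge carried by the para 4-methoxy oxygen, and the C9 hydroxyl then adds to it with loss of a proton to the reduced quinone. The closest known reaction type is the DDQ oxidative cycloetherification of para-alkoxybenzylic C–H bonds that bear a pendant alcohol. Ring B closes by 5-exo-trig attack of the C9 oxygen on C7', completing C7'–O–C9–C8–C8'. The new C7' centre (S) is substrate-controlled: the cis relation of the C9 and C7' arms on ring A allows only the cis-fused bicycle, and the aryl group takes the convex exo face, anti to the C8'–C9' bond, to avoid the C9' methylene. The step needs site selectivity for C7'–H over the ring-A ether C7–H, secured by the pivalate on Ar1 (a poor donor para to C7) against the methoxy- and silyloxy-substituted Ar2. It also needs restraint against further oxidation of the new benzylic ether C–H, secured by near-stoichiometric oxidant, low temperature and dry conditions.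

Step 11
Reactants: 18 protected furofuran
Product: 19 4-[(1S,3aR,4S,6aR)-4-(3-hydroxy-4,5-dimethoxyphenyl)tetrahydro-1H,3H-furo[3,4-c]furan-1-yl]-2-methoxyphenol (target)
Conditions: K2CO3 (3 equiv), MeOH, rt → 40 °C; then 1 M HCl to pH 6
Reagents that add atoms: none
Why: Base-mediated methanolysis, in which methoxide cleaves the aryl pivalate by transesterification and the aryl silyl ether by attack at silicon, conditions under which the bis-benzylic ether core and its four stereocentres should be inert.

**Compound list**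

1 | 3-hydroxy-4,5-dimethoxybenzaldehyde | COc1cc(C=O)cc(O)c1OC | starting material
2 | dimethyl succinate | COC(=O)CCC(=O)OC | starting material
3 | methyl 2-(3-hydroxy-4,5-dimethoxyphenyl)-5-oxotetrahydrofuran-3-carboxylate (paraconic ester lactone, stereoisomer mixture, not isolated) | COC(=O)C1CC(=O)OC1c1cc(O)c(OC)c(OC)c1 | intermediate
4 | (E)-4-(3-hydroxy-4,5-dimethoxyphenyl)-3-(methoxycarbonyl)but-3-enoic acid | COC(=O)/C(CC(=O)O)=C/c1cc(O)c(OC)c(OC)c1 | intermediate
5 | (R)-4-(3-hydroxy-4,5-dimethoxyphenyl)-3-(methoxycarbonyl)butanoic acid | COC(=O)[C@H](Cc1cc(O)c(OC)c(OC)c1)CC(=O)O | intermediate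
6 | (R)-4-(3-hydroxy-4,5-dimethoxyphenyl)-3-(hydroxymethyl)butanoic acid (not isolated) | OC[C@H](Cc1cc(O)c(OC)c(OC)c1)CC(=O)O | intermediate
7 | (R)-4-(3-hydroxy-4,5-dimethoxybenzyl)dihydrofuran-2(3H)-one | O=C1C[C@@H](Cc2cc(O)c(OC)c(OC)c2)CO1 | intermediate
8 | (R)-4-{3-[tert-butyl(dimethyl)silyloxy]-4,5-dimethoxybenzyl}dihydrofuran-2(3H)-one | O=C1C[C@@H](Cc2cc(O[Si](C)(C)C(C)(C)C)c(OC)c(OC)c2)CO1 | intermediate
9 | vanillin | COc1cc(C=O)ccc1O | starting material
10 | 4-formyl-2-methoxyphenyl pivalate | COc1cc(C=O)ccc1OC(=O)C(C)(C)C | intermediate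
11 | lithium enolate of 8 (not isolated) | [Li+].[O-]C1=C[C@@H](Cc2cc(O[Si](C)(C)C(C)(C)C)c(OC)c(OC)c2)CO1 | intermediate
12 | 4-{[(3S,4R)-4-{3-[tert-butyl(dimethyl)silyloxy]-4,5-dimethoxybenzyl}-2-oxotetrahydrofuran-3-yl](hydroxy)methyl}-2-methoxyphenyl pivalate (both C7 epimers) | COc1cc(C(O)[C@H]2C(=O)OC[C@@H]2Cc3cc(O[Si](C)(C)C(C)(C)C)c(OC)c(OC)c3)ccc1OC(=O)C(C)(C)C | intermediate
13 | (2R,3R)-2-[(4-hydroxy-3-methoxyphenyl)(hydroxy)methyl]-3-{3-[tert-butyl(dimethyl)silyloxy]-4,5-dimethoxybenzyl}butane-1,4-diol (both C7 epimers) | COc1cc(C(O)[C@@H](CO)[C@H](CO)Cc2cc(O[Si](C)(C)C(C)(C)C)c(OC)c(OC)c2)ccc1O | intermediate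
14 | para-hydroxybenzylic C7 cation from 13 (not isolated) | COc1cc([CH+][C@@H](CO)[C@H](CO)Cc2cc(O[Si](C)(C)C(C)(C)C)c(OC)c(OC)c2)ccc1O | intermediate
15 | [(2S,3R,4R)-4-{3-[tert-butyl(dimethyl)silyloxy]-4,5-dimethoxybenzyl}-2-(4-hydroxy-3-methoxyphenyl)tetrahydrofuran-3-yl]methanol | COc1cc([C@H]2OC[C@H](Cc3cc(O[Si](C)(C)C(C)(C)C)c(OC)c(OC)c3)[C@@H]2CO)ccc1O | intermediate
16 | 4-[(2S,3R,4R)-4-{3-[tert-butyl(dimethyl)silyloxy]-4,5-dimethoxybenzyl}-3-(hydroxymethyl)tetrahydrofuran-2-yl]-2-methoxyphenyl pivalate | COc1cc([C@H]2OC[C@H](Cc3cc(O[Si](C)(C)C(C)(C)C)c(OC)c(OC)c3)[C@@H]2CO)ccc1OC(=O)C(C)(C)C | intermediate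
17 | C7' benzylic cation from 16 (not isolated) | COc1cc([C@H]2OC[C@H]([CH+]c3cc(O[Si](C)(C)C(C)(C)C)c(OC)c(OC)c3)[C@@H]2CO)ccc1OC(=O)C(C)(C)C | intermediate
18 | 4-[(1S,3aR,4S,6aR)-4-{3-[tert-butyl(dimethyl)silyloxy]-4,5-dimethoxyphenyl}tetrahydro-1H,3H-furo[3,4-c]furan-1-yl]-2-methoxyphenyl pivalate | COc1cc([C@H]2OC[C@H]3[C@@H]2CO[C@@H]3c2cc(O[Si](C)(C)C(C)(C)C)c(OC)c(OC)c2)ccc1OC(=O)C(C)(C)C | intermediate
19 | 4-[(1S,3aR,4S,6aR)-4-(3-hydroxy-4,5-dimethoxyphenyl)tetrahydro-1H,3H-furo[3,4-c]furan-1-yl]-2-methoxyphenol | COc1cc([C@H]2OC[C@H]3[C@@H]2CO[C@@H]3c2cc(O)c(OC)c(OC)c2)ccc1O | target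

**Count**

Total steps: 11. Longest linear sequence: 10 steps (1 → 4 → 5 → 7 → 8 → 12 → 13 → 15 → 16 → 18 → 19); vanillin enters through the one-step side branch 9 → 10.

**Steps most likely to fail**

Step 10. Hydride abstraction may be slow because the 4-methoxy group of Ar2 is twisted out of conjugation by its two ortho neighbours. The product may also be oxidised further at its new benzylic ether C–H, or capture of the cation may show poor facial selectivity. The fallback sets out from 16 and comes back at 18, making the same C7'–O bond by a radical relay instead of hydride abstraction. PhI(OAc)2 and I2 under visible light (cyclohexane–CH2Cl2, NaHCO3) should convert the C9 alcohol into the C9 hypoiodite of 16 F1. Homolysis gives the C9 alkoxy radical, which takes hydrogen from C7' through a six-membered transition state, whereas C7–H would need a five-membered one. The benzylic radical is then oxidised to cation 17 and closes to 18. Site selectivity then rests on geometry and not on the electronic difference between the two arenes.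

Step 8. The C7 cation may alkylate the electron-rich Ar2 ring to give a six-membered carbocycle instead of the ether, the ring may close cis, or the silyl ether may be lost under acid. The fallback sets out from 8 and 10 and comes back at 15; Ar1 is brought in by alkylation and the C7–O bond is formed oxidatively under neutral conditions. NaBH4 (MeOH, 0 °C) reduces 10 to 4-(hydroxymethyl)-2-methoxyphenyl pivalate F2, and PBr3 (Et2O, 0 °C) gives 4-(bromomethyl)-2-methoxyphenyl pivalate F3. Enolate 11 is alkylated anti to the C8' arm to give the trans-dibenzyl lactone F4. LiAlH4 (THF, 0 °C) reduces the lactone and cleaves the pivalate to the phenolic dibenzylbutanediol F5. DDQ (1 equiv, CH2Cl2, rt) oxidises the free para-phenol of Ar1 much faster than the Ar2 methylene, giving the C7 quinone methide F6, which the C9' hydroxyl captures by 5-exo-trig addition to give 15.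

Step 1. The phenoxide of 1 may precipitate or slow the condensation, so that conversion stays low and the excess methoxide consumes the aldehyde in side reactions. The fallback sets out from 1 and comes back at 7; the phenol is masked with a base-stable group through the lactone stage. BnBr and K2CO3 (DMF) give 3-(benzyloxy)-4,5-dimethoxybenzaldehyde F7, and Stobbe condensation with 2 (NaOMe, MeOH, reflux) gives the benzyloxy half-ester F8. Hydrogenation with the rhodium catalyst of step 2, which leaves the benzyl ether intact, gives the (R)-half-ester F9. The Ca(BH4)2 reduction and acid lactonisation of step 3 give the benzyloxy lactone F10, and H2 over Pd/C (EtOAc) removes the benzyl group to give 7.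

**Further compounds**

F1 | step 10 | 4-[(2S,3R,4R)-4-{3-[tert-butyl(dimethyl)silyloxy]-4,5-dimethoxybenzyl}-3-(iodooxymethyl)tetrahydrofuran-2-yl]-2-methoxyphenyl pivalate (C9 hypoiodite of 16) | COc1cc([C@H]2OC[C@H](Cc3cc(O[Si](C)(C)C(C)(C)C)c(OC)c(OC)c3)[C@@H]2COI)ccc1OC(=O)C(C)(C)C
F2 | step 8 | 4-(hydroxymethyl)-2-methoxyphenyl pivalate | COc1cc(CO)ccc1OC(=O)C(C)(C)C
F3 | step 8 | 4-(bromomethyl)-2-methoxyphenyl pivalate | COc1cc(CBr)ccc1OC(=O)C(C)(C)C
F4 | step 8 | 4-{[(3R,4R)-4-{3-[tert-butyl(dimethyl)silyloxy]-4,5-dimethoxybenzyl}-2-oxotetrahydrofuran-3-yl]methyl}-2-methoxyphenyl pivalate | COc1cc(C[C@H]2C(=O)OC[C@@H]2Cc3cc(O[Si](C)(C)C(C)(C)C)c(OC)c(OC)c3)ccc1OC(=O)C(C)(C)C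
F5 | step 8 | (2R,3R)-2-(4-hydroxy-3-methoxybenzyl)-3-{3-[tert-butyl(dimethyl)silyloxy]-4,5-dimethoxybenzyl}butane-1,4-diol | COc1cc(C[C@@H](CO)[C@H](CO)Cc2cc(O[Si](C)(C)C(C)(C)C)c(OC)c(OC)c2)ccc1O
F6 | step 8 | C7 para-quinone methide of F5 | COC1=CC(=C[C@@H](CO)[C@H](CO)Cc2cc(O[Si](C)(C)C(C)(C)C)c(OC)c(OC)c2)C=CC1=O
F7 | step 1 | 3-(benzyloxy)-4,5-dimethoxybenzaldehyde | COc1cc(C=O)cc(OCc2ccccc2)c1OC
F8 | step 1 | (E)-4-[3-(benzyloxy)-4,5-dimethoxyphenyl]-3-(methoxycarbonyl)but-3-enoic acid | COC(=O)/C(CC(=O)O)=C/c1cc(OCc2ccccc2)c(OC)c(OC)c1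
F9 | step 1 | (R)-4-[3-(benzyloxy)-4,5-dimethoxyphenyl]-3-(methoxycarbonyl)butanoic acid | COC(=O)[C@H](Cc1cc(OCc2ccccc2)c(OC)c(OC)c1)CC(=O)O
F10 | step 1 | (R)-4-[3-(benzyloxy)-4,5-dimethoxybenzyl]dihydrofuran-2(3H)-one | O=C1C[C@@H](Cc2cc(OCc3ccccc3)c(OC)c(OC)c2)CO1
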